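The central benzene (ring A) is built last, from two pieces that map onto its alternating oxygen/carbon pattern. C3(CH2)–C4(OH)–C5(CH2)–C6(OH) comes from a 2,4-disubstituted 3-oxoglutaric anhydride that already carries both butyrylfilicinic acid arms, and C1(butyryl)–C2(O) from 1-ethoxyhex-1-yn-3-one. In one operation the annulation forms C2–C3 and C1–C6, expels CO2 and aromatises ring A with all six substituents in place. The anhydride arises from di-tert-butyl 3-oxopentanedioate and the Mannich base of butyrylfilicinic acid. Its six acidic OH groups are silylated in the flask, so that the pyranone diene is the only nucleophile. BCl3 finally frees the C2 hydroxyl.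

Key step: step 8

Remark: enols are drawn as one tautomer; 7 is racemic and 8–10 are epimer mixtures at the CH centres next to the central ketone, which end as aromatic C3 and C5; ring A is numbered C1 (butyryl), C2 (O), C3 (CH2), C4 (OH), C5 (CH2), C6 (OH), and pyranone carbons C3–C6 keep these numbers.

Short name used below: butyrylfilicinylmethyl = (5-butanoyl-2,6-dihydroxy-3,3-dimethyl-4-oxocyclohexa-1,5-dien-1-yl)methyl.

Step 1
Reactants: 1 1-(2,4,6-trihydroxyphenyl)butan-1-one
Product: 3 butyrylfilicinic acid, via 3-methylphlorobutyrophenone 2 (not isolated)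
Conditions: MeI (2.2 equiv), NaOMe (3 equiv), MeOH, 0 °C to rt; then 1 M HCl
Reagents that add atoms: iodomethane, CI
Why: Dearomatising double C-methylation of an acylphloroglucinolate, the classical entry to acylfilicinic acids; the second methyl group enters at the already methylated, most electron-rich ring carbon, so 3 should be the main product after separation from under- and over-methylated congeners, and no stereocentre arises.

Step 2
Reactants: 3 butyrylfilicinic acid
Product: 4 2-butanoyl-4-[(dimethylamino)methyl]-3,5-dihydroxy-6,6-dimethylcyclohexa-2,4-dien-1-one (Mannich base, inner salt)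
Conditions: Eschenmoser's salt (1.05 equiv), MeCN, 0 °C to rt; then aq NaHCO3 (1 equiv)
Reagents that add atoms: N,N-dimethylmethylideneammonium iodide (Eschenmoser's salt), C=[N+](C)C.[I-]
Why: Mannich reaction in which the only free ring CH of enol 3 attacks the preformed iminium ion; the absence of free formaldehyde should suppress coupling of two arms through a methylene bridge.

Step 3
Reactants: 4 Mannich base of butyrylfilicinic acid (2.2 equiv); 5 di-tert-butyl 3-oxopentanedioate
Product: 8 di-tert-butyl 2,4-bis(butyrylfilicinylmethyl)-3-oxopentanedioate, via enone methide 6 (not isolated), via mono-alkylated keto diester 7 (not isolated)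
Conditions: 1,4-dioxane, 70 °C, N2 sweep; then 1 M HCl wash
Reagents that add atoms: none
Why: Thermal loss of dimethylamine from 4 gives the enone methide 6, which the enol of the β-keto ester traps by Michael addition; after the first alkylation the unsubstituted C4 methylene of the pentanedioate is the less hindered acidic site, so the second arm should enter there (2,4- and not 2,2-substitution), and the two new CH centres are formed without control because they are lost later.

Step 4
Reactants: 8 di-tert-butyl 2,4-bis(butyrylfilicinylmethyl)-3-oxopentanedioate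
Product: 9 2,4-bis(butyrylfilicinylmethyl)-3-oxopentanedioic acid
Conditions: TFA/CH2Cl2 (1:3), 0 °C; evaporation with toluene below 20 °C
Reagents that add atoms: none
Why: Acidolysis of tert-butyl esters with loss of isobutene under anhydrous conditions at 0 °C, where the 2,4-disubstituted β-keto diacid should neither decarboxylate nor cyclodehydrate before use.

Step 5
Reactants: 9 2,4-bis(butyrylfilicinylmethyl)-3-oxopentanedioic acid
Product: 10 2,4-bis(butyrylfilicinylmethyl)-3-oxoglutaric anhydride (3,5-disubstituted oxane-2,4,6-trione)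
Conditions: DCC (1.0 equiv), THF, 0 °C; filtration; filtrate used at once
Reagents that add atoms: none
Why: Carbodiimide cyclodehydration of a 1,5-diacid to the six-membered anhydride; without an acyl-transfer catalyst the second carboxyl group should be the fastest nucleophile for the O-acylisourea, and the product rests as its conjugated 4-hydroxypyran-2,6-dione enol.

Step 6
Reactants: 11 ethoxyethyne; 12 butanal
Product: 14 (±)-1-ethoxyhex-1-yn-3-ol, via lithium ethoxyacetylide 13 (not isolated)
Conditions: n-BuLi (1.0 equiv), THF, −78 °C; then 12, −78 to −20 °C; then H2O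
Reagents that add atoms: none
Why: Deprotonation of the terminal alkyne and 1,2-addition of the lithium acetylide to the aldehyde; the carbinol centre is formed racemic and is removed in step 7.

Step 7
Reactants: 14 (±)-1-ethoxyhex-1-yn-3-ol
Product: 15 1-ethoxyhex-1-yn-3-one
Conditions: activated MnO2 (10 equiv), CH2Cl2, rt
Reagents that add atoms: none
Why: MnO2 oxidation of a propargylic alcohol under neutral conditions, which avoids the acid-catalysed Meyer–Schuster rearrangement of the ynol ether.

Step 8
Reactants: 10 2,4-bis(butyrylfilicinylmethyl)-3-oxoglutaric anhydride; 15 1-ethoxyhex-1-yn-3-one (1.5 equiv)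
Product: 19 1-[2-ethoxy-4,6-dihydroxy-3,5-bis(butyrylfilicinylmethyl)phenyl]butan-1-one (ring A 2-O-ethyl ether of the target), via hexakis-silyl pyranone 16 (not isolated), via bridged lactone 17 (not isolated), via hexakis-silyl arene 18 (not isolated)
Conditions: BSA (8 equiv), toluene, 50 °C; then 15, 80 °C; then 1 M HCl, THF, 0 °C to rt
Reagents that add atoms: none
Why: Proposed new method: exhaustive O-silylation turns 10 into 16, a 3,5-dialkyl-4,6-bis(silyloxy)-2-pyranone (a cyclic 1,1,3-trioxygenated diene) whose four arm enols are capped, so that the pyranone is the only nucleophilic π system and no free oxygen can add to the ynone or open an anhydride. Its terminus C3 adds to the ethoxy-bearing carbon of 15 in the Michael sense (C2–C3 of ring A), the carbon alpha to the butyryl group then bonds to the oxygen-stabilised C6 (C1–C6) in a strongly asynchronous [4+2] addition giving bridged lactone 17, and retro-[4+2] loss of CO2 (the former anhydride C2 with the ring oxygen) delivers arene 18, which acid work-up desilylates to 19. The closest known reaction types are the Tamura annulation of homophthalic and glutaconic anhydrides with alkynes and the 2-pyranone–alkyne Diels–Alder benzannulation with extrusion of CO2, neither of which has been shown for a 3-oxoglutaric anhydride or an alkoxy ynone. Ring A closes in the second bond formation as a six-membered closure onto the carbonyl-type C6, whose oxygen stays outside the new ring (6-exo-trig). No stereocentre is set, since the two bridgeheads of 17 become aromatic carbons. The step needs one ynone orientation and C- instead of O-bonding: the push-pull polarisation of 15 (only its ethoxy carbon is electrophilic) and the fact that either carbon flanking C4 leads to the same arene secure the first, the silyl capping secures the second.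

Step 9
Reactants: 19 ring A 2-O-ethyl ether
Product: 20 1-[2,4,6-trihydroxy-3,5-bis(butyrylfilicinylmethyl)phenyl]butan-1-one (target, CNP0086314.0)
Conditions: BCl3 (8 equiv), CH2Cl2, −78 to 0 °C; then H2O
Reagents that add atoms: none
Why: Chelation-assisted dealkylation of an aryl alkyl ether ortho to an acyl group by BCl3 (boron binds the butyryl and ether oxygens, chloride removes the ethyl group); the low temperature should leave the methylene bridges untouched.

Compound list
1 | 1-(2,4,6-trihydroxyphenyl)butan-1-one | CCCC(=O)c1c(O)cc(O)cc1O | starting material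
2 | 1-(2,4,6-trihydroxy-3-methylphenyl)butan-1-one | CCCC(=O)c1c(O)cc(O)c(C)c1O | intermediate
3 | butyrylfilicinic acid, 2-butanoyl-3,5-dihydroxy-6,6-dimethylcyclohexa-2,4-dien-1-one | CCCC(=O)C1=C(O)C=C(O)C(C)(C)C1=O | intermediate
4 | 2-butanoyl-4-[(dimethylamino)methyl]-3,5-dihydroxy-6,6-dimethylcyclohexa-2,4-dien-1-one | CCCC(=O)C1=C(O)C(CN(C)C)=C(O)C(C)(C)C1=O | intermediate
5 | di-tert-butyl 3-oxopentanedioate | CC(C)(C)OC(=O)CC(=O)CC(=O)OC(C)(C)C | starting material
6 | 2-butanoyl-3-hydroxy-4,4-dimethyl-6-methylidenecyclohex-2-ene-1,5-dione (enone methide) | CCCC(=O)C1=C(O)C(C)(C)C(=O)C(=C)C1=O | intermediate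
7 | di-tert-butyl 2-(butyrylfilicinylmethyl)-3-oxopentanedioate, racemic | CC(C)(C)OC(=O)CC(=O)C(CC1=C(O)C(C)(C)C(=O)C(C(=O)CCC)=C1O)C(=O)OC(C)(C)C | intermediate
8 | di-tert-butyl 2,4-bis(butyrylfilicinylmethyl)-3-oxopentanedioate, epimer mixture at C2 and C4 | CC(C)(C)OC(=O)C(CC1=C(O)C(C)(C)C(=O)C(C(=O)CCC)=C1O)C(=O)C(CC1=C(O)C(C)(C)C(=O)C(C(=O)CCC)=C1O)C(=O)OC(C)(C)C | intermediate
9 | 2,4-bis(butyrylfilicinylmethyl)-3-oxopentanedioic acid, epimer mixture at C2 and C4 | OC(=O)C(CC1=C(O)C(C)(C)C(=O)C(C(=O)CCC)=C1O)C(=O)C(CC1=C(O)C(C)(C)C(=O)C(C(=O)CCC)=C1O)C(=O)O | intermediate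
10 | 2,4-bis(butyrylfilicinylmethyl)-3-oxoglutaric anhydride, 3,5-bis(butyrylfilicinylmethyl)oxane-2,4,6-trione, ring CH centres enolizable and undefined | O=C1OC(=O)C(CC2=C(O)C(C)(C)C(=O)C(C(=O)CCC)=C2O)C(=O)C1CC3=C(O)C(C)(C)C(=O)C(C(=O)CCC)=C3O | intermediate
11 | ethoxyethyne | CCOC#C | starting material
12 | butanal | CCCC=O | starting material
13 | lithium ethoxyacetylide | [Li]C#COCC | intermediate
14 | (±)-1-ethoxyhex-1-yn-3-ol | CCCC(O)C#COCC | intermediate
15 | 1-ethoxyhex-1-yn-3-one | CCCC(=O)C#COCC | intermediate
16 | 4,6-bis(trimethylsilyloxy)-2H-pyran-2-one bearing at C3 and C5 a butyrylfilicinylmethyl group with both enol oxygens trimethylsilylated (hexakis-silyl derivative of 10) | O=C1OC(O[Si](C)(C)C)=C(CC2=C(O[Si](C)(C)C)C(C)(C)C(=O)C(C(=O)CCC)=C2O[Si](C)(C)C)C(O[Si](C)(C)C)=C1CC3=C(O[Si](C)(C)C)C(C)(C)C(=O)C(C(=O)CCC)=C3O[Si](C)(C)C | intermediate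
17 | 7-butanoyl-8-ethoxy-1,5-bis(trimethylsilyloxy)-2-oxabicyclo[2.2.2]octa-5,7-dien-3-one bearing the two silylated arms at C4 and C6, racemic | O=C1OC2(O[Si](C)(C)C)C(CC3=C(O[Si](C)(C)C)C(C)(C)C(=O)C(C(=O)CCC)=C3O[Si](C)(C)C)=C(O[Si](C)(C)C)C1(CC4=C(O[Si](C)(C)C)C(C)(C)C(=O)C(C(=O)CCC)=C4O[Si](C)(C)C)C(OCC)=C2C(=O)CCC | intermediate
18 | hexakis(trimethylsilyl) ether of 19 (ring A 4-O and 6-O, four arm enol oxygens) | CCCC(=O)c1c(OCC)c(CC2=C(O[Si](C)(C)C)C(C)(C)C(=O)C(C(=O)CCC)=C2O[Si](C)(C)C)c(O[Si](C)(C)C)c(CC3=C(O[Si](C)(C)C)C(C)(C)C(=O)C(C(=O)CCC)=C3O[Si](C)(C)C)c1O[Si](C)(C)C | intermediate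
19 | 1-[2-ethoxy-4,6-dihydroxy-3,5-bis(butyrylfilicinylmethyl)phenyl]butan-1-one | CCCC(=O)c1c(OCC)c(CC2=C(O)C(C)(C)C(=O)C(C(=O)CCC)=C2O)c(O)c(CC3=C(O)C(C)(C)C(=O)C(C(=O)CCC)=C3O)c1O | intermediate
20 | 1-[2,4,6-trihydroxy-3,5-bis(butyrylfilicinylmethyl)phenyl]butan-1-one, no stereocentre | CCCC(=O)C1=C(O)C(Cc2c(O)c(CC3=C(O)C(C)(C)C(=O)C(C(=O)CCC)=C3O)c(O)c(C(=O)CCC)c2O)=C(O)C(C)(C)C1=O | target

Total step count: 9. Longest linear sequence: 7 steps (steps 1, 2, 3, 4, 5, 8, 9); steps 6 and 7 form the side branch to 15.

Steps most likely to fail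

Step 8 (Proposed new method). The ynone may be too weak a partner for the hindered, fully substituted diene, so that desilylation, loss of an arm by retro-Michael cleavage or thermal decay of the ynol ether outruns C–C bond formation. The fallback uses known chemistry and sets out from Mannich base 4 together with starting material 1. Heating 1 with 4 (2.2 equiv) in 1,4-dioxane at 70–80 °C generates enone methide 6, which alkylates the two free ring carbons of the acylphloroglucinol. This is the classical Mannich-base route to methylene-bridged acylphloroglucinols. The first arm gives 1-[3-(butyrylfilicinylmethyl)-2,4,6-trihydroxyphenyl]butan-1-one F1, and the second arm gives the target, so the fallback comes back at 20.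

Step 5. Activation of a carboxyl group beside four acidic arm enols may lead to acyl transfer onto an arm oxygen (six-membered enol lactone) instead of anhydride closure, or to decarboxylation of the β-keto diacid. The fallback sets out from 8 and caps the arms before any carboxyl group is freed.
- Trimethylsilyldiazomethane in toluene/MeOH O-methylates the four enols to the tetra-O-methyl ether of 8 F2. Enol-ether regioisomers within an arm are carried together, and one is drawn.
- TFA then gives the tetra-O-methyl diacid F3, and DCC gives the tetra-O-methyl anhydride F4, which has no acidic or nucleophilic arm oxygen.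
- F4 is annulated with 15 as its sodium enolate (NaH, THF, 0 °C to rt) to the tetra-O-methyl ether of 19 F5.
- Excess BCl3 followed by aqueous HCl removes the ethyl group and the four enol methyl groups, so the fallback comes back at 20.

Step 3. Retro-Mannich loss of the aminomethyl group from 4 may lead to self-coupling of arms, the second alkylation may stall, or liberated dimethylamine may condense with the keto ester. The fallback inverts the polarity and sets out from 5 and 3. Treating 5 with Eschenmoser's salt (2 equiv) and iPr2NEt gives di-tert-butyl 2,4-bis[(dimethylamino)methyl]-3-oxopentanedioate F6. Warming F6 with 3 (2 equiv) eliminates dimethylamine to the α-methylene β-keto ester, to which the acidic ring CH of 3 adds in a Michael reaction at each end. The fallback comes back at 8.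

Further compounds
F1 | step 8 | 1-[3-(butyrylfilicinylmethyl)-2,4,6-trihydroxyphenyl]butan-1-one | CCCC(=O)c1c(O)cc(O)c(CC2=C(O)C(C)(C)C(=O)C(C(=O)CCC)=C2O)c1O
F2 | step 5 | di-tert-butyl 2,4-bis[(5-butanoyl-2,6-dimethoxy-3,3-dimethyl-4-oxocyclohexa-1,5-dien-1-yl)methyl]-3-oxopentanedioate, epimer mixture | CC(C)(C)OC(=O)C(CC1=C(OC)C(C)(C)C(=O)C(C(=O)CCC)=C1OC)C(=O)C(CC1=C(OC)C(C)(C)C(=O)C(C(=O)CCC)=C1OC)C(=O)OC(C)(C)C
F3 | step 5 | 2,4-bis[(5-butanoyl-2,6-dimethoxy-3,3-dimethyl-4-oxocyclohexa-1,5-dien-1-yl)methyl]-3-oxopentanedioic acid, epimer mixture | OC(=O)C(CC1=C(OC)C(C)(C)C(=O)C(C(=O)CCC)=C1OC)C(=O)C(CC1=C(OC)C(C)(C)C(=O)C(C(=O)CCC)=C1OC)C(=O)O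
F4 | step 5 | 3,5-bis[(5-butanoyl-2,6-dimethoxy-3,3-dimethyl-4-oxocyclohexa-1,5-dien-1-yl)methyl]oxane-2,4,6-trione | O=C1OC(=O)C(CC2=C(OC)C(C)(C)C(=O)C(C(=O)CCC)=C2OC)C(=O)C1CC3=C(OC)C(C)(C)C(=O)C(C(=O)CCC)=C3OC
F5 | step 5 | 1-{2-ethoxy-4,6-dihydroxy-3,5-bis[(5-butanoyl-2,6-dimethoxy-3,3-dimethyl-4-oxocyclohexa-1,5-dien-1-yl)methyl]phenyl}butan-1-one | CCCC(=O)c1c(OCC)c(CC2=C(OC)C(C)(C)C(=O)C(C(=O)CCC)=C2OC)c(O)c(CC3=C(OC)C(C)(C)C(=O)C(C(=O)CCC)=C3OC)c1O
F6 | step 3 | di-tert-butyl 2,4-bis[(dimethylamino)methyl]-3-oxopentanedioate, epimer mixture | CC(C)(C)OC(=O)C(CN(C)C)C(=O)C(CN(C)C)C(=O)OC(C)(C)C
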